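**Plan**

- Retrosynthesis: the side chain is cut at C12–C13 (syn-carbocupration of a 4-silyloxybut-2-ynoate fixes 13Z); the decalin is then cut at C5–C10 and C6–C7 together, a retro-[4+2] of ring B.
- Enabling feature: in ring B the two-carbon unit C5–C6 faces the four-carbon unit C7–C8–C9–C10, C8 carries the exocyclic methylene, and C1–C4 of ring A link C10 to C5. So C7=C8–C9=C10 (methylene stored as a C8–CH2SiMe3 group) is a diene, C5=C6 a dienophile, and ring A the four-carbon tether of an acyclic triene.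
- Forward: the tetrasubstituted C9=C10 bond is built with fixed geometry from 2-acetylbutyrolactone (enol triflate, B-alkyl Suzuki coupling). The lactone carbonyl becomes the 2-(silylmethyl)diene, an N-enoyl oxazolidinone is attached at C5=C6, and one Me2AlCl-promoted intramolecular Diels–Alder reaction closes rings A and B at once.
- Helpers and their removal: the acyl oxazolidinone on C6 (activation, absolute control) leaves by hydrolysis and radical decarboxylation. The silyl group leaves in a protodesilylation that creates the 8(17)-methylene and C9–H. The lactone oxygen is stored as a C12 chloride that later becomes the organocopper.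
- Stereochemistry: C5 and C10 come from the endo cycloaddition on the face opposite the (R)-4-benzyl group with the (E) C9=C10 geometry; C9 from axial protonation anti to the angular methyl; 13Z from syn addition of the organocopper.

Key step: step 11

Remark: labdane numbering is used for positions (ring A = C1–C5 and C10, ring B = C5–C10, C17 = methylene carbon, C20 = angular methyl). Compounds 1, 4, 16 and 29 and the simple reagents are taken as commercial.

**Step 1**
Reactants: 1 2,2-dimethylpent-4-en-1-ol; 2 tert-butyldimethylsilyl chloride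
Product: 3 tert-butyl[(2,2-dimethylpent-4-en-1-yl)oxy]dimethylsilane
Conditions: imidazole, DMF, 0 °C to rt
Reagents that add atoms: tert-butyldimethylsilyl chloride, CC(C)(C)[Si](C)(C)Cl
Why: Standard silylation of the primary (neopentyl) alcohol masks the future C5 oxygen through the organoboron and organocerium steps.

**Step 2**
Reactants: 4 2-acetylbutyrolactone; 5 trifluoromethanesulfonic anhydride
Product: 6 (E)-1-(2-oxooxolan-3-ylidene)ethyl trifluoromethanesulfonate
Conditions: Tf2O, 25 % aq. Me4NOH, toluene, 5 °C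
Reagents that add atoms: trifluoromethanesulfonic anhydride, O=S(=O)(OS(=O)(=O)C(F)(F)F)C(F)(F)F
Why: Stereoselective enol triflation of a β-keto ester: with the non-coordinating Me4N+ counter-ion the enolate oxygen lies anti to the lactone carbonyl (no chelate, dipole minimisation), so O-sulfonylation should give the (E)-enol triflate with the methyl cis to the carbonyl.

**Step 3**
Reactants: 3 tert-butyl[(2,2-dimethylpent-4-en-1-yl)oxy]dimethylsilane; 6 (E)-1-(2-oxooxolan-3-ylidene)ethyl trifluoromethanesulfonate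
Product: 8 (E)-3-{7-[(tert-butyldimethylsilyl)oxy]-6,6-dimethylheptan-2-ylidene}oxolan-2-one, via alkylborane 7 (not isolated)
Conditions: 9-BBN, THF, 0 °C to rt; then 6, PdCl2(dppf) (5 mol %), AsPh3, Cs2CO3, DMF/THF/H2O, rt
Reagents that add atoms: none
Why: Anti-Markovnikov hydroboration followed by B-alkyl Suzuki–Miyaura coupling; oxidative addition to the β-triflyloxy enoate and reductive elimination both go with retention, so the chain takes the place of the triflate and the tetrasubstituted alkene geometry (chain cis to the ring CH2) is fixed.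

**Step 4**
Reactants: 8 (E)-3-{7-[(tert-butyldimethylsilyl)oxy]-6,6-dimethylheptan-2-ylidene}oxolan-2-one; 9 (trimethylsilyl)methylmagnesium chloride
Product: 11 (E)-9-[(tert-butyldimethylsilyl)oxy]-4,8,8-trimethyl-3-[3-(trimethylsilyl)prop-1-en-2-yl]non-3-en-1-ol, via bis(silylmethyl) carbinol 10 (not isolated)
Conditions: Me3SiCH2MgCl (5 equiv), CeCl3 (5 equiv), THF, −78 °C to rt; aq. NH4Cl; then silica gel, CH2Cl2, rt
Reagents that add atoms: (trimethylsilyl)methylmagnesium chloride, C[Si](C)(C)C[Mg]Cl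
Why: Twofold 1,2-addition of the weakly basic organocerium reagent to the lactone carbonyl (conjugate addition is blocked by the fully substituted β-carbon) gives a bis(β-silyl) tertiary carbinol whose acid-mediated Peterson elimination expels one silyl group; this known ester-to-2-(silylmethyl)alkene conversion leaves the C9=C10 geometry untouched and frees the C12 hydroxyl.

**Step 5**
Reactants: 11 (E)-9-[(tert-butyldimethylsilyl)oxy]-4,8,8-trimethyl-3-[3-(trimethylsilyl)prop-1-en-2-yl]non-3-en-1-ol; 12 carbon tetrachloride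
Product: 13 (E)-tert-butyl({9-chloro-2,2,6-trimethyl-7-[3-(trimethylsilyl)prop-1-en-2-yl]non-6-en-1-yl}oxy)dimethylsilane
Conditions: PPh3, CCl4, CH2Cl2, rt
Reagents that add atoms: carbon tetrachloride, ClC(Cl)(Cl)Cl
Why: Appel reaction: SN2 displacement of the alkoxyphosphonium ion at the unhindered primary carbon under neutral conditions stores the C12 oxygen as a chloride that should survive until it is turned into the organometallic, while silyl ether, diene and allylsilane are untouched.

**Step 6**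
Reactants: 13 (E)-tert-butyl({9-chloro-2,2,6-trimethyl-7-[3-(trimethylsilyl)prop-1-en-2-yl]non-6-en-1-yl}oxy)dimethylsilane
Product: 14 (E)-9-chloro-2,2,6-trimethyl-7-[3-(trimethylsilyl)prop-1-en-2-yl]non-6-en-1-ol
Conditions: TBAF, AcOH (1:1), THF, rt
Reagents that add atoms: none
Why: Fluoride cleavage of the silyl ether, buffered with acetic acid so that neither E2 elimination of the chloride nor attack on the allylic C–Si bond should compete.

**Step 7**
Reactants: 14 (E)-9-chloro-2,2,6-trimethyl-7-[3-(trimethylsilyl)prop-1-en-2-yl]non-6-en-1-ol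
Product: 15 (E)-9-chloro-2,2,6-trimethyl-7-[3-(trimethylsilyl)prop-1-en-2-yl]non-6-enal
Conditions: DMP, NaHCO3, CH2Cl2, 0 °C to rt
Reagents that add atoms: none
Why: Hypervalent-iodine oxidation of the primary alcohol under bicarbonate buffering gives the non-enolisable α-quaternary aldehyde without acid that would harm the allylsilane.

**Step 8**
Reactants: 16 (R)-4-benzyloxazolidin-2-one; 17 bromoacetyl bromide
Product: 18 (R)-4-benzyl-3-(bromoacetyl)oxazolidin-2-one
Conditions: n-BuLi, THF, −78 °C; then BrCH2COBr, −78 to 0 °C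
Reagents that add atoms: bromoacetyl bromide, O=C(Br)CBr
Why: N-Acylation of the lithiated oxazolidinone at the acyl bromide, which is far more electrophilic than the alkyl bromide, leaves the stereocentre untouched.

**Step 9**
Reactants: 18 (R)-4-benzyl-3-(bromoacetyl)oxazolidin-2-one; 19 triethyl phosphite
Product: 20 diethyl {2-[(R)-4-benzyl-2-oxooxazolidin-3-yl]-2-oxoethyl}phosphonate
Conditions: P(OEt)3, neat, 90 °C
Reagents that add atoms: triethyl phosphite, CCOP(OCC)OCC
Why: Michaelis–Arbuzov reaction of the α-bromo imide gives the stabilised phosphonate.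

**Step 10**
Reactants: 15 (E)-9-chloro-2,2,6-trimethyl-7-[3-(trimethylsilyl)prop-1-en-2-yl]non-6-enal; 20 diethyl {2-[(R)-4-benzyl-2-oxooxazolidin-3-yl]-2-oxoethyl}phosphonate
Product: 21 (R)-4-benzyl-3-{(2E,8E)-11-chloro-4,4,8-trimethyl-9-[3-(trimethylsilyl)prop-1-en-2-yl]undeca-2,8-dienoyl}oxazolidin-2-one
Conditions: LiCl, i-Pr2NEt, MeCN, rt
Reagents that add atoms: none
Why: Horner–Wadsworth–Emmons olefination with a LiCl/amine base is (E)-selective for stabilised phosphonates and bulky aldehydes and attaches the activating, stereodirecting N-enoyl oxazolidinone to C5=C6.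

**Step 11**
Reactants: 21 (R)-4-benzyl-3-{(2E,8E)-11-chloro-4,4,8-trimethyl-9-[3-(trimethylsilyl)prop-1-en-2-yl]undeca-2,8-dienoyl}oxazolidin-2-one
Product: 22 (R)-4-benzyl-3-{(1R,4aR,8aR)-4-(2-chloroethyl)-4a,8,8-trimethyl-3-[(trimethylsilyl)methyl]-1,2,4a,5,6,7,8,8a-octahydronaphthalene-1-carbonyl}oxazolidin-2-one
Conditions: Me2AlCl (2.0 equiv), CH2Cl2, −40 to 0 °C; aq. KNaC4H4O6 (potassium sodium tartrate) quench
Reagents that add atoms: none
Why: Chelation of Me2AlCl by the two imide carbonyls gives a cationic, s-cis-locked N-enoyl oxazolidinone whose C5=C6 bond adds suprafacially across the termini of the diene C7=C8–C9=C10 in an asynchronous concerted [4+2] cycloaddition, the C5–C10 bond leading and the C6–C7 bond following. The closest known reaction type is the dialkylaluminium chloride-promoted intramolecular Diels–Alder reaction of chiral trienimides (type 1, four-carbon tether), combined with the known use of 2-(silylmethyl)dienes as masked exocyclic-methylene dienes. Ring A closes through the C5–C10 bond as the six-membered ring spanned by the C1–C4 tether in the fused mode, and ring B is the cyclohexene formed by the cycloaddition itself, its new C8=C9 bond holding the allylsilane. C10 (quaternary) and C5 are set relative to each other by the (E) geometry of the C9=C10 bond (chain outside, methyl inside) together with the endo transition state, which places 5-H and the C10 methyl anti (trans-decalin); C6 follows from the (E)-dienophile and is erased later. The absolute sense comes from the (R)-4-benzyl group, which shields one face of the chelated dienophile so that the diene should add to the Cα-re face. The step needs endo over exo and one π-face, secured by the chelate, the enoyl geometry and the fixed diene geometry; no regiochemical alternative exists because the tether allows only the C5–C10/C6–C7 pairing.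

**Step 12**
Reactants: 22 (R)-4-benzyl-3-{(1R,4aR,8aR)-4-(2-chloroethyl)-4a,8,8-trimethyl-3-[(trimethylsilyl)methyl]-1,2,4a,5,6,7,8,8a-octahydronaphthalene-1-carbonyl}oxazolidin-2-one
Product: 23 (R)-4-benzyl-3-[(1R,4R,4aS,8aR)-4-(2-chloroethyl)-4a,8,8-trimethyl-3-methylidenedecahydronaphthalene-1-carbonyl]oxazolidin-2-one
Conditions: CF3CO2H (2 equiv), CH2Cl2, −40 to −20 °C; then aq. NaHCO3
Reagents that add atoms: none
Why: SE2′ protodesilylation of the allylsilane: the proton should add to C9 axially on the face anti to the axial C10 methyl, the β-silyl cation at C8 loses silicon to give the 8(17)-methylene, and C9 is thereby set with its hydrogen cis to 5-H and the side chain equatorial.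

**Step 13**
Reactants: 23 (R)-4-benzyl-3-[(1R,4R,4aS,8aR)-4-(2-chloroethyl)-4a,8,8-trimethyl-3-methylidenedecahydronaphthalene-1-carbonyl]oxazolidin-2-one; 24 hydrogen peroxide
Product: 26 (1R,4R,4aS,8aR)-4-(2-chloroethyl)-4a,8,8-trimethyl-3-methylidenedecahydronaphthalene-1-carboxylic acid, via peroxy acid 25 (not isolated)
Conditions: LiOH, H2O2, THF/H2O, 0 °C; then aq. Na2SO3; then dilute HCl to pH 3
Reagents that add atoms: hydrogen peroxide, OO
Why: Lithium hydroperoxide attacks the exocyclic imide carbonyl selectively, the percarboxylate is reduced by sulfite before acidification so that no epoxidising peracid meets the alkene, and the auxiliary is recovered.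

**Step 14**
Reactants: 26 (1R,4R,4aS,8aR)-4-(2-chloroethyl)-4a,8,8-trimethyl-3-methylidenedecahydronaphthalene-1-carboxylic acid
Product: 28 (1R,4aR,8aR)-1-(2-chloroethyl)-5,5,8a-trimethyl-2-methylidenedecahydronaphthalene, via N-acyloxyphthalimide 27 (not isolated)
Conditions: N-hydroxyphthalimide, DIC, DMAP (cat.), CH2Cl2, rt; filtered, concentrated; then diethyl 2,6-dimethyl-1,4-dihydropyridine-3,5-dicarboxylate, Ru(bpy)3Cl2 (1 mol %), DMF, blue LEDs, rt
Reagents that add atoms: none
Why: Barton-type radical reductive decarboxylation through the redox-active ester: single-electron reduction releases CO2 and the secondary C6 radical, which takes hydrogen from the dihydropyridine, so the activating group should leave without touching the chloride or the alkene.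

**Step 15**
Reactants: 29 tert-butyldimethyl(prop-2-yn-1-yloxy)silane; 30 di-tert-butyl dicarbonate
Product: 31 tert-butyl 4-[(tert-butyldimethylsilyl)oxy]but-2-ynoate
Conditions: n-BuLi, THF, −78 °C; then Boc2O, −78 to 0 °C; aq. NH4Cl
Reagents that add atoms: di-tert-butyl dicarbonate, CC(C)(C)OC(=O)OC(=O)OC(C)(C)C
Why: Acylation of the lithium acetylide with the dicarbonate is a standard route to tert-butyl alkynoates.

**Step 16**
Reactants: 28 (1R,4aR,8aR)-1-(2-chloroethyl)-5,5,8a-trimethyl-2-methylidenedecahydronaphthalene; 31 tert-butyl 4-[(tert-butyldimethylsilyl)oxy]but-2-ynoate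
Product: 35 tert-butyl (2Z)-3-{[(tert-butyldimethylsilyl)oxy]methyl}-5-[(1R,4aR,8aR)-5,5,8a-trimethyl-2-methylidenedecahydronaphthalen-1-yl]pent-2-enoate, via Grignard reagent 32 (not isolated), via alkylcopper 33 (not isolated), via alkenylcopper 34 (not isolated)
Conditions: Mg (I2-activated), THF, reflux; then CuBr·SMe2 (1.0 equiv), −45 °C; then 31, −78 °C; aq. NH4Cl at −78 °C
Reagents that add atoms: none
Why: Grignard formation from the primary chloride, transmetallation to the alkylcopper and syn-carbocupration of the ynoate at −78 °C place alkyl and copper cis on the β- and α-carbons; protonation with retention should give the (Z)-enoate with CH2OSi and ester cis, as in the known additions to 4-silyloxybut-2-ynoates.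

**Step 17**
Reactants: 35 tert-butyl (2Z)-3-{[(tert-butyldimethylsilyl)oxy]methyl}-5-[(1R,4aR,8aR)-5,5,8a-trimethyl-2-methylidenedecahydronaphthalen-1-yl]pent-2-enoate; 36 acetic anhydride
Product: 38 tert-butyl (2Z)-3-(acetoxymethyl)-5-[(1R,4aR,8aR)-5,5,8a-trimethyl-2-methylidenedecahydronaphthalen-1-yl]pent-2-enoate, via hydroxy ester 37 (not isolated)
Conditions: HF·pyridine, pyridine, THF, 0 °C; then Ac2O, DMAP, 0 °C
Reagents that add atoms: acetic anhydride, CC(=O)OC(C)=O
Why: Buffered fluoride desilylation gives the (Z)-γ-hydroxy tert-butyl ester, whose bulky ester should resist lactonisation long enough for DMAP-catalysed acetylation in the same flask.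

**Step 18**
Reactants: 38 tert-butyl (2Z)-3-(acetoxymethyl)-5-[(1R,4aR,8aR)-5,5,8a-trimethyl-2-methylidenedecahydronaphthalen-1-yl]pent-2-enoate
Product: 40 (2Z)-3-(acetoxymethyl)-5-[(1R,4aR,8aR)-5,5,8a-trimethyl-2-methylidenedecahydronaphthalen-1-yl]pent-2-enoic acid, via trimethylsilyl ester 39 (not isolated)
Conditions: TMSOTf, 2,6-lutidine, CH2Cl2, 0 °C; then H2O
Reagents that add atoms: none
Why: Silyl triflate-mediated cleavage of the tert-butyl ester (O-silylation, loss of isobutene) under a hindered base gives the silyl ester, hydrolysed on work-up, under conditions that should spare the acetate and not protonate the exocyclic alkene.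

**Compound list**

1 | 2,2-dimethylpent-4-en-1-ol | C=CCC(C)(C)CO | starting material
2 | tert-butyldimethylsilyl chloride | CC(C)(C)[Si](C)(C)Cl | starting material
3 | tert-butyl[(2,2-dimethylpent-4-en-1-yl)oxy]dimethylsilane | C=CCC(C)(C)CO[Si](C)(C)C(C)(C)C | intermediate
4 | 2-acetylbutyrolactone (3-acetyloxolan-2-one) | CC(=O)C1CCOC1=O | starting material
5 | trifluoromethanesulfonic anhydride | O=S(=O)(OS(=O)(=O)C(F)(F)F)C(F)(F)F | starting material
6 | (E)-1-(2-oxooxolan-3-ylidene)ethyl trifluoromethanesulfonate | C/C(OS(=O)(=O)C(F)(F)F)=C1/CCOC1=O | intermediate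
7 | 9-{5-[(tert-butyldimethylsilyl)oxy]-4,4-dimethylpentyl}-9-borabicyclo[3.3.1]nonane | CC(C)(C)[Si](C)(C)OCC(C)(C)CCCB1C2CCCC1CCC2 | intermediate
8 | (E)-3-{7-[(tert-butyldimethylsilyl)oxy]-6,6-dimethylheptan-2-ylidene}oxolan-2-one | C/C(CCCC(C)(C)CO[Si](C)(C)C(C)(C)C)=C1/CCOC1=O | intermediate
9 | (trimethylsilyl)methylmagnesium chloride | C[Si](C)(C)C[Mg]Cl | starting material
10 | (E)-9-[(tert-butyldimethylsilyl)oxy]-3-[2-hydroxy-1,3-bis(trimethylsilyl)propan-2-yl]-4,8,8-trimethylnon-3-en-1-ol | C[Si](C)(C)CC(O)(C[Si](C)(C)C)/C(CCO)=C(\C)CCCC(C)(C)CO[Si](C)(C)C(C)(C)C | intermediate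
11 | (E)-9-[(tert-butyldimethylsilyl)oxy]-4,8,8-trimethyl-3-[3-(trimethylsilyl)prop-1-en-2-yl]non-3-en-1-ol | C=C(C[Si](C)(C)C)/C(CCO)=C(\C)CCCC(C)(C)CO[Si](C)(C)C(C)(C)C | intermediate
12 | carbon tetrachloride | ClC(Cl)(Cl)Cl | starting material
13 | (E)-tert-butyl({9-chloro-2,2,6-trimethyl-7-[3-(trimethylsilyl)prop-1-en-2-yl]non-6-en-1-yl}oxy)dimethylsilane | C=C(C[Si](C)(C)C)/C(CCCl)=C(\C)CCCC(C)(C)CO[Si](C)(C)C(C)(C)C | intermediate
14 | (E)-9-chloro-2,2,6-trimethyl-7-[3-(trimethylsilyl)prop-1-en-2-yl]non-6-en-1-ol | C=C(C[Si](C)(C)C)/C(CCCl)=C(\C)CCCC(C)(C)CO | intermediate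
15 | (E)-9-chloro-2,2,6-trimethyl-7-[3-(trimethylsilyl)prop-1-en-2-yl]non-6-enal | C=C(C[Si](C)(C)C)/C(CCCl)=C(\C)CCCC(C)(C)C=O | intermediate
16 | (R)-4-benzyloxazolidin-2-one | O=C1N[C@H](Cc2ccccc2)CO1 | starting material
17 | bromoacetyl bromide | O=C(Br)CBr | starting material
18 | (R)-4-benzyl-3-(bromoacetyl)oxazolidin-2-one | O=C(CBr)N1[C@H](Cc2ccccc2)COC1=O | intermediate
19 | triethyl phosphite | CCOP(OCC)OCC | starting material
20 | diethyl {2-[(R)-4-benzyl-2-oxooxazolidin-3-yl]-2-oxoethyl}phosphonate | CCOP(=O)(CC(=O)N1[C@H](Cc2ccccc2)COC1=O)OCC | intermediate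
21 | (R)-4-benzyl-3-{(2E,8E)-11-chloro-4,4,8-trimethyl-9-[3-(trimethylsilyl)prop-1-en-2-yl]undeca-2,8-dienoyl}oxazolidin-2-one | C=C(C[Si](C)(C)C)/C(CCCl)=C(\C)CCCC(C)(C)/C=C/C(=O)N1[C@H](Cc2ccccc2)COC1=O | intermediate
22 | (R)-4-benzyl-3-{(1R,4aR,8aR)-4-(2-chloroethyl)-4a,8,8-trimethyl-3-[(trimethylsilyl)methyl]-1,2,4a,5,6,7,8,8a-octahydronaphthalene-1-carbonyl}oxazolidin-2-one (trans-fused; acyl on C6 cis to 5-H) | ClCCC1=C(C[Si](C)(C)C)C[C@@H](C(=O)N3[C@H](Cc4ccccc4)COC3=O)[C@@H]2C(C)(C)CCC[C@@]12C | intermediate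
23 | (R)-4-benzyl-3-[(1R,4R,4aS,8aR)-4-(2-chloroethyl)-4a,8,8-trimethyl-3-methylidenedecahydronaphthalene-1-carbonyl]oxazolidin-2-one | C=C1C[C@@H](C(=O)N3[C@H](Cc4ccccc4)COC3=O)[C@@H]2C(C)(C)CCC[C@@]2(C)[C@@H]1CCCl | intermediate
24 | hydrogen peroxide | OO | starting material
25 | (1R,4R,4aS,8aR)-4-(2-chloroethyl)-4a,8,8-trimethyl-3-methylidenedecahydronaphthalene-1-carboperoxoic acid | C=C1C[C@@H](C(=O)OO)[C@@H]2C(C)(C)CCC[C@@]2(C)[C@@H]1CCCl | intermediate
26 | (1R,4R,4aS,8aR)-4-(2-chloroethyl)-4a,8,8-trimethyl-3-methylidenedecahydronaphthalene-1-carboxylic acid | C=C1C[C@@H](C(=O)O)[C@@H]2C(C)(C)CCC[C@@]2(C)[C@@H]1CCCl | intermediate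
27 | 1,3-dioxoisoindolin-2-yl (1R,4R,4aS,8aR)-4-(2-chloroethyl)-4a,8,8-trimethyl-3-methylidenedecahydronaphthalene-1-carboxylate | C=C1C[C@@H](C(=O)ON3C(=O)c4ccccc4C3=O)[C@@H]2C(C)(C)CCC[C@@]2(C)[C@@H]1CCCl | intermediate
28 | (1R,4aR,8aR)-1-(2-chloroethyl)-5,5,8a-trimethyl-2-methylidenedecahydronaphthalene | C=C1CC[C@@H]2C(C)(C)CCC[C@@]2(C)[C@@H]1CCCl | intermediate
29 | tert-butyldimethyl(prop-2-yn-1-yloxy)silane | C#CCO[Si](C)(C)C(C)(C)C | starting material
30 | di-tert-butyl dicarbonate | CC(C)(C)OC(=O)OC(=O)OC(C)(C)C | starting material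
31 | tert-butyl 4-[(tert-butyldimethylsilyl)oxy]but-2-ynoate | CC(C)(C)OC(=O)C#CCO[Si](C)(C)C(C)(C)C | intermediate
32 | {2-[(1R,4aR,8aR)-5,5,8a-trimethyl-2-methylidenedecahydronaphthalen-1-yl]ethyl}magnesium chloride | C=C1CC[C@@H]2C(C)(C)CCC[C@@]2(C)[C@@H]1CC[Mg]Cl | intermediate
33 | {2-[(1R,4aR,8aR)-5,5,8a-trimethyl-2-methylidenedecahydronaphthalen-1-yl]ethyl}copper | C=C1CC[C@@H]2C(C)(C)CCC[C@@]2(C)[C@@H]1CC[Cu] | intermediate
34 | tert-butyl (2E)-3-{[(tert-butyldimethylsilyl)oxy]methyl}-2-cuprio-5-[(1R,4aR,8aR)-5,5,8a-trimethyl-2-methylidenedecahydronaphthalen-1-yl]pent-2-enoate (copper cis to the alkyl chain) | C=C1CC[C@@H]2C(C)(C)CCC[C@@]2(C)[C@@H]1CC/C(CO[Si](C)(C)C(C)(C)C)=C(\[Cu])C(=O)OC(C)(C)C | intermediate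
35 | tert-butyl (2Z)-3-{[(tert-butyldimethylsilyl)oxy]methyl}-5-[(1R,4aR,8aR)-5,5,8a-trimethyl-2-methylidenedecahydronaphthalen-1-yl]pent-2-enoate | C=C1CC[C@@H]2C(C)(C)CCC[C@@]2(C)[C@@H]1CC/C(=C/C(=O)OC(C)(C)C)CO[Si](C)(C)C(C)(C)C | intermediate
36 | acetic anhydride | CC(=O)OC(C)=O | starting material
37 | tert-butyl (2Z)-3-(hydroxymethyl)-5-[(1R,4aR,8aR)-5,5,8a-trimethyl-2-methylidenedecahydronaphthalen-1-yl]pent-2-enoate | C=C1CC[C@@H]2C(C)(C)CCC[C@@]2(C)[C@@H]1CC/C(=C/C(=O)OC(C)(C)C)CO | intermediate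
38 | tert-butyl (2Z)-3-(acetoxymethyl)-5-[(1R,4aR,8aR)-5,5,8a-trimethyl-2-methylidenedecahydronaphthalen-1-yl]pent-2-enoate | C=C1CC[C@@H]2C(C)(C)CCC[C@@]2(C)[C@@H]1CC/C(=C/C(=O)OC(C)(C)C)COC(C)=O | intermediate
39 | trimethylsilyl (2Z)-3-(acetoxymethyl)-5-[(1R,4aR,8aR)-5,5,8a-trimethyl-2-methylidenedecahydronaphthalen-1-yl]pent-2-enoate | C=C1CC[C@@H]2C(C)(C)CCC[C@@]2(C)[C@@H]1CC/C(=C/C(=O)O[Si](C)(C)C)COC(C)=O | intermediate
40 | (2Z)-3-(acetoxymethyl)-5-[(1R,4aR,8aR)-5,5,8a-trimethyl-2-methylidenedecahydronaphthalen-1-yl]pent-2-enoic acid (16-acetoxy-ent-labda-8(17),13Z-dien-15-oic acid; 5R,9R,10R) | C=C1CC[C@@H]2C(C)(C)CCC[C@@]2(C)[C@@H]1CC/C(=C/C(=O)O)COC(C)=O | target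

**Summary**

Total step count: 18. Longest linear sequence: 14 steps (1, 3, 4, 5, 6, 7, 10, 11, 12, 13, 14, 16, 17, 18).

**Steps most likely to fail**

Step 11. The endo (trans-fusion) and facial selectivity may erode as the 1,3-diaxial contact between the C10 methyl and the axial C4 methyl develops in the transition state, and the Lewis acid may desilylate or oligomerise the electron-rich allylsilane diene. The fallback sets out from aldehyde 15 and comes back at acid 26; it replaces chelate and auxiliary control by iminium activation and catalyst control without a Lewis acid. Wittig olefination of 15 with (triphenylphosphoranylidene)acetaldehyde in toluene at 80 °C should give (2E,8E)-11-chloro-4,4,8-trimethyl-9-[3-(trimethylsilyl)prop-1-en-2-yl]undeca-2,8-dienal F1. An intramolecular Diels–Alder reaction of F1 catalysed by a 5-benzyl-2-tert-butyl-3-methylimidazolidin-4-one salt (the enantiomer that delivers the diene to the same enal face as in step 11) in aqueous acetonitrile at −20 °C should give (1R,4aR,8aR)-4-(2-chloroethyl)-4a,8,8-trimethyl-3-[(trimethylsilyl)methyl]-1,2,4a,5,6,7,8,8a-octahydronaphthalene-1-carbaldehyde F2. Protodesilylation as in step 12 should give (1R,4R,4aS,8aR)-4-(2-chloroethyl)-4a,8,8-trimethyl-3-methylidenedecahydronaphthalene-1-carbaldehyde F3, and Pinnick oxidation (NaClO2, NaH2PO4, 2-methylbut-2-ene, t-BuOH/H2O) should give 26.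

Step 2. The (E) selectivity of the enol triflation may be incomplete, or the geometry may leak during the coupling of step 3; this would place the tether on the inside of the diene and lead into the cis-fused series. The fallback sets out from 3 and comes back at 11; it builds the tetrasubstituted alkene by a directed syn-carbometallation instead. Hydroboration–oxidation of 3 (9-BBN; NaOH, H2O2) should give 5-[(tert-butyldimethylsilyl)oxy]-4,4-dimethylpentan-1-ol F4, and I2/PPh3/imidazole should give tert-butyl[(5-iodo-2,2-dimethylpentyl)oxy]dimethylsilane F5. Alkylation of the dilithium salt of but-3-yn-1-ol with F5 (THF/DMPU) should give 9-[(tert-butyldimethylsilyl)oxy]-8,8-dimethylnon-3-yn-1-ol F6. Alkoxide-directed, Fe(acac)3-catalysed syn-carbomagnesiation with MeMgBr (methyl to the distal alkyne carbon) followed by iodinolysis should give (E)-9-[(tert-butyldimethylsilyl)oxy]-3-iodo-4,8,8-trimethylnon-3-en-1-ol F7. Negishi coupling of F7 with [3-(trimethylsilyl)prop-1-en-2-yl]zinc bromide (from (2-bromoallyl)trimethylsilane, t-BuLi, ZnBr2) under Pd(PPh3)4 should give 11 with retention.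

Step 17. The liberated (Z)-γ-hydroxy enoate may lactonise to the butenolide before it is acetylated. The fallback sets out from 31 and 28 and comes back at 38; it puts the acetate in place before the carbon–carbon bond is formed, where the linear alkyne cannot lactonise. Desilylation of 31 (HF·pyridine, THF) should give tert-butyl 4-hydroxybut-2-ynoate F8, and Ac2O/pyridine/DMAP should give tert-butyl 4-acetoxybut-2-ynoate F9. Addition of alkylcopper 33 (made from 28 as in step 16) to F9 at −78 °C should give tert-butyl (2E)-3-(acetoxymethyl)-2-cuprio-5-[(1R,4aR,8aR)-5,5,8a-trimethyl-2-methylidenedecahydronaphthalen-1-yl]pent-2-enoate F10, and protonation at −78 °C should give 38 directly.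

**Further compounds**

F1 | step 11 | (2E,8E)-11-chloro-4,4,8-trimethyl-9-[3-(trimethylsilyl)prop-1-en-2-yl]undeca-2,8-dienal | C=C(C[Si](C)(C)C)/C(CCCl)=C(\C)CCCC(C)(C)/C=C/C=O
F2 | step 11 | (1R,4aR,8aR)-4-(2-chloroethyl)-4a,8,8-trimethyl-3-[(trimethylsilyl)methyl]-1,2,4a,5,6,7,8,8a-octahydronaphthalene-1-carbaldehyde | ClCCC1=C(C[Si](C)(C)C)C[C@@H](C=O)[C@@H]2C(C)(C)CCC[C@@]12C
F3 | step 11 | (1R,4R,4aS,8aR)-4-(2-chloroethyl)-4a,8,8-trimethyl-3-methylidenedecahydronaphthalene-1-carbaldehyde | C=C1C[C@@H](C=O)[C@@H]2C(C)(C)CCC[C@@]2(C)[C@@H]1CCCl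
F4 | step 2 | 5-[(tert-butyldimethylsilyl)oxy]-4,4-dimethylpentan-1-ol | CC(C)(C)[Si](C)(C)OCC(C)(C)CCCO
F5 | step 2 | tert-butyl[(5-iodo-2,2-dimethylpentyl)oxy]dimethylsilane | CC(C)(C)[Si](C)(C)OCC(C)(C)CCCI
F6 | step 2 | 9-[(tert-butyldimethylsilyl)oxy]-8,8-dimethylnon-3-yn-1-ol | OCCC#CCCCC(C)(C)CO[Si](C)(C)C(C)(C)C
F7 | step 2 | (E)-9-[(tert-butyldimethylsilyl)oxy]-3-iodo-4,8,8-trimethylnon-3-en-1-ol | OCC/C(I)=C(/C)CCCC(C)(C)CO[Si](C)(C)C(C)(C)C
F8 | step 17 | tert-butyl 4-hydroxybut-2-ynoate | CC(C)(C)OC(=O)C#CCO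
F9 | step 17 | tert-butyl 4-acetoxybut-2-ynoate | CC(C)(C)OC(=O)C#CCOC(C)=O
F10 | step 17 | tert-butyl (2E)-3-(acetoxymethyl)-2-cuprio-5-[(1R,4aR,8aR)-5,5,8a-trimethyl-2-methylidenedecahydronaphthalen-1-yl]pent-2-enoate | C=C1CC[C@@H]2C(C)(C)CCC[C@@]2(C)[C@@H]1CC/C(COC(C)=O)=C(\[Cu])C(=O)OC(C)(C)C
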